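The flavone is disconnected by cutting the C3 methine out of ring C: without that carbon, which sits between C2 and the C4 carbonyl, the pyranone is the furan ring of a 2-aryl-3-oxybenzofuran. In the forward direction dichlorocarbene is added to the C2=C3 enol-ether bond of such a furan; opening of the cyclopropane with loss of chloride forms C2–C3 and C3–C4 and enlarges the five-membered ring to the 3-chloropyranone in one operation. The precursor is the tert-butyldimethylsilyl enol ether of a 2-arylbenzofuran-3(2H)-one with three benzyl ethers on ring A and two triisopropylsilyl ethers on ring B, built from a symmetric phenol and an α-bromo arylacetate.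

Key step: step 9

Remark: the target is drawn as the free bis(hydrogen sulfate), so sulfate monoesters are written in that neutral form; in the flask the silylated disulfate would be carried as its bis(pyridinium) salt, and the target is released from its salt on a sulfonic acid resin (H+ form) in the work-up of the last step.

Step 1
Reactants: 1 3,4,5-tris(benzyloxy)benzaldehyde
Product: 3 3,4,5-tris(benzyloxy)phenol, via aryl formate 2 (not isolated)
Conditions: mCPBA, CH2Cl2, 0 °C → rt; then K2CO3 (cat.), MeOH, rt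
Reagents that add atoms: mCPBA (3-chloroperoxybenzoic acid), O=C(OO)c1cccc(Cl)c1
Why: Baeyer–Villiger (Dakin-type) oxidation, in which the electron-rich trialkoxyaryl group migrates in the Criegee adduct to give the aryl formate, which carbonate in methanol transesterifies to the phenol without touching the benzyl ethers.

Step 2
Reactants: 4 3,4-dihydroxyphenylacetic acid
Product: 5 allyl (3,4-dihydroxyphenyl)acetate
Conditions: allyl alcohol (solvent), TsOH·H2O (cat.), 80 °C
Reagents that add atoms: allyl alcohol, C=CCO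
Why: Fischer esterification in neat allyl alcohol, to which the catechol is inert; the allyl ester is chosen because it can later be removed under neutral conditions that spare aryl silyl ethers.

Step 3
Reactants: 5 allyl (3,4-dihydroxyphenyl)acetate
Product: 6 allyl [3,4-bis(triisopropylsilyloxy)phenyl]acetate
Conditions: TIPSCl, imidazole, DMF, rt → 40 °C
Reagents that add atoms: triisopropylsilyl chloride, CC(C)[Si](Cl)(C(C)C)C(C)C
Why: Imidazole-assisted O-silylation of both phenols; the bulky aryl triisopropylsilyl ethers should tolerate the enolate, carbonate, acid, carbene and hydrogenation conditions ahead and fall to fluoride at the end.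

Step 4
Reactants: 6 allyl [3,4-bis(triisopropylsilyloxy)phenyl]acetate
Product: 8 allyl 2-bromo-2-[3,4-bis(triisopropylsilyloxy)phenyl]acetate (racemic), via lithium enolate 7 (not isolated)
Conditions: LiN(SiMe3)2, THF, −78 °C; then added to NBS, THF, −78 °C
Reagents that add atoms: N-bromosuccinimide, O=C1CCC(=O)N1Br
Why: Enolate α-bromination, in which the benzylic ester enolate is brominated at carbon by NBS and inverse addition at −78 °C suppresses coupling of enolate with product; the new stereocentre is racemic and is erased in step 8.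

Step 5
Reactants: 3 3,4,5-tris(benzyloxy)phenol; 8 allyl 2-bromo-2-[3,4-bis(triisopropylsilyloxy)phenyl]acetate
Product: 9 allyl 2-[3,4-bis(triisopropylsilyloxy)phenyl]-2-[3,4,5-tris(benzyloxy)phenoxy]acetate (racemic)
Conditions: K2CO3, acetone, rt → 40 °C
Reagents that add atoms: none
Why: Williamson ether synthesis (SN2) of the phenoxide on the activated benzylic α-bromo ester under mild carbonate conditions; the phenol is symmetric, so only one ether can form, and the stereocentre stays racemic.

Step 6
Reactants: 9 allyl 2-[3,4-bis(triisopropylsilyloxy)phenyl]-2-[3,4,5-tris(benzyloxy)phenoxy]acetate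
Product: 10 2-[3,4-bis(triisopropylsilyloxy)phenyl]-2-[3,4,5-tris(benzyloxy)phenoxy]acetic acid (racemic)
Conditions: Pd(PPh3)4 (cat.), morpholine, THF, rt; aq. citric acid work-up
Reagents that add atoms: none
Why: Tsuji–Trost deallylation, in which zerovalent palladium ionises the allyl ester to a π-allyl complex that morpholine captures, freeing the acid without hydroxide and so without risk to the aryl silyl ethers.

Step 7
Reactants: 10 2-[3,4-bis(triisopropylsilyloxy)phenyl]-2-[3,4,5-tris(benzyloxy)phenoxy]acetic acid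
Product: 12 4,5,6-tris(benzyloxy)-2-[3,4-bis(triisopropylsilyloxy)phenyl]benzofuran-3(2H)-one (racemic), via mixed trifluoroacetic anhydride 11 (not isolated)
Conditions: (CF3CO)2O, CH2Cl2, 0 °C → rt
Reagents that add atoms: none
Why: Intramolecular Friedel–Crafts acylation through the mixed anhydride, in which the ring carbon ortho to the ether oxygen, activated by three ortho/para oxygens, closes the five-membered ketone ring without a Lewis acid; both ortho positions of the symmetric aryloxy ring are equivalent, so one regioisomer results.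

Step 8
Reactants: 12 4,5,6-tris(benzyloxy)-2-[3,4-bis(triisopropylsilyloxy)phenyl]benzofuran-3(2H)-one
Product: 13 4,5,6-tris(benzyloxy)-3-(tert-butyldimethylsilyloxy)-2-[3,4-bis(triisopropylsilyloxy)phenyl]benzofuran
Conditions: TBSOTf, Et3N, CH2Cl2, 0 °C, under argon
Reagents that add atoms: tert-butyldimethylsilyl triflate, CC(C)(C)[Si](C)(C)OS(=O)(=O)C(F)(F)F
Why: Soft enolisation and O-silylation, in which the C2–H is acidified by the ketone, the ring oxygen and the aryl group and silylation on oxygen is driven by formation of the aromatic benzofuran; the air-sensitive ketone would be used directly, and its stereocentre disappears here.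

Step 9
Reactants: 13 4,5,6-tris(benzyloxy)-3-(tert-butyldimethylsilyloxy)-2-[3,4-bis(triisopropylsilyloxy)phenyl]benzofuran; 14 sodium trichloroacetate
Product: 17 5,6,7-tris(benzyloxy)-3-chloro-2-[3,4-bis(triisopropylsilyloxy)phenyl]-4H-chromen-4-one, via dichlorocyclopropane 15 (not isolated), via silyloxybenzopyrylium chloride 16 (not isolated)
Conditions: Cl3CCO2Na (added in portions), DME, 85 °C
Reagents that add atoms: sodium trichloroacetate (14), [Na+].[O-]C(=O)C(Cl)(Cl)Cl
Why: Proposed new method: thermal decarboxylation of Cl3CCO2Na gives CCl3− and then dichlorocarbene, an electrophile that adds in a cheletropic [2+1] fashion to the furan C2=C3 bond, the most nucleophilic π bond because it carries both the ring oxygen and the silyloxy group, to give the fused gem-dichlorocyclopropane 15. The endo chloride then ionises with concerted disrotatory, two-electron electrocyclic opening of the cyclopropyl cation, which breaks the old furan C2–C3 bond, so that ring C is closed not by a cyclisation but by one-carbon ring enlargement, the carbene carbon becoming C3 bonded to C2 and C4 in the aromatic 3-chloro-4-silyloxybenzopyrylium ion 16. Chloride takes the silyl group from the oxocarbenium oxygen and releases the 3-chloroflavone, with aromatisation to the pyrylium and then the pyranone as driving force. The closest known reaction types are the Ciamician–Dennstedt dihalocarbene expansion of pyrroles and indoles to 3-halopyridines and 3-haloquinolines and the dihalocarbene expansion of cyclic silyl enol ethers to α-halo enones; the 3-silyloxybenzofuran substrate is the new element. No stereocentre is formed. The step needs addition to the enol-ether bond and not to the alkoxy arenes or benzylic C–H bonds, which the two oxygen donors on that bond and slow generation of a limited excess of carbene under neutral aprotic conditions should secure, and it needs opening of the internal cyclopropane bond, which the donor pair O1/OSi and the rule that only the endo chloride can leave to give an in-ring allyl cation should secure.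

Step 10
Reactants: 17 5,6,7-tris(benzyloxy)-3-chloro-2-[3,4-bis(triisopropylsilyloxy)phenyl]-4H-chromen-4-one
Product: 18 5,6,7-trihydroxy-2-[3,4-bis(triisopropylsilyloxy)phenyl]-4H-chromen-4-one
Conditions: H2 (1 atm), Pd/C, NaOAc, EtOAc/MeOH, rt
Reagents that add atoms: none
Why: Catalytic hydrogenolysis, which cleaves the three aryl benzyl ethers and reduces the C3–Cl bond of the α-chloro enone together, with NaOAc taking up HCl without slowing debenzylation as an amine base would; the flavone C2=C3 bond and the aryl silyl ethers should be inert under these mild conditions.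

Step 11
Reactants: 18 5,6,7-trihydroxy-2-[3,4-bis(triisopropylsilyloxy)phenyl]-4H-chromen-4-one
Product: 19 5-hydroxy-4-oxo-2-[3,4-bis(triisopropylsilyloxy)phenyl]-4H-chromene-6,7-diyl bis(hydrogen sulfate)
Conditions: SO3·pyridine (excess), pyridine, rt → 40 °C, under argon
Reagents that add atoms: sulfur trioxide–pyridine complex, O=S(=O)([O-])[n+]1ccccc1
Why: O-Sulfation with the SO3–pyridine complex at the 6- and 7-hydroxyls, whereas the 5-hydroxyl is held in a strong hydrogen bond to the C4 carbonyl and is the least nucleophilic, and the ring B phenols are masked as silyl ethers.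

Step 12
Reactants: 19 5-hydroxy-4-oxo-2-[3,4-bis(triisopropylsilyloxy)phenyl]-4H-chromene-6,7-diyl bis(hydrogen sulfate)
Product: 20 6-hydroxyluteolin 6,7-disulfate, 2-(3,4-dihydroxyphenyl)-5-hydroxy-4-oxo-4H-chromene-6,7-diyl bis(hydrogen sulfate)
Conditions: TBAF, AcOH, THF, 0 °C; then Dowex 50WX8 (H+ form), H2O/MeOH, 0 °C, freeze-drying
Reagents that add atoms: none
Why: Fluoride-induced cleavage of the two aryl silyl ethers, buffered with acetic acid so that the catechol is not exposed to base and air; aryl sulfate monoesters are stable to fluoride, and cold exchange on the acid resin should give the hydrogen sulfate form drawn for the target.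

Compound list
1 | 3,4,5-tris(benzyloxy)benzaldehyde | O=Cc1cc(OCc2ccccc2)c(OCc2ccccc2)c(OCc2ccccc2)c1 | starting material
2 | 3,4,5-tris(benzyloxy)phenyl formate | O=COc1cc(OCc2ccccc2)c(OCc2ccccc2)c(OCc2ccccc2)c1 | intermediate
3 | 3,4,5-tris(benzyloxy)phenol | Oc1cc(OCc2ccccc2)c(OCc2ccccc2)c(OCc2ccccc2)c1 | intermediate
4 | 3,4-dihydroxyphenylacetic acid | OC(=O)Cc1ccc(O)c(O)c1 | starting material
5 | allyl (3,4-dihydroxyphenyl)acetate | C=CCOC(=O)Cc1ccc(O)c(O)c1 | intermediate
6 | allyl [3,4-bis(triisopropylsilyloxy)phenyl]acetate | C=CCOC(=O)Cc1ccc(O[Si](C(C)C)(C(C)C)C(C)C)c(O[Si](C(C)C)(C(C)C)C(C)C)c1 | intermediate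
7 | lithium enolate of 6 (double-bond geometry not defined) | [Li]OC(OCC=C)=Cc1ccc(O[Si](C(C)C)(C(C)C)C(C)C)c(O[Si](C(C)C)(C(C)C)C(C)C)c1 | intermediate
8 | allyl 2-bromo-2-[3,4-bis(triisopropylsilyloxy)phenyl]acetate (racemic) | C=CCOC(=O)C(Br)c1ccc(O[Si](C(C)C)(C(C)C)C(C)C)c(O[Si](C(C)C)(C(C)C)C(C)C)c1 | intermediate
9 | allyl 2-[3,4-bis(triisopropylsilyloxy)phenyl]-2-[3,4,5-tris(benzyloxy)phenoxy]acetate (racemic) | C=CCOC(=O)C(Oc1cc(OCc2ccccc2)c(OCc2ccccc2)c(OCc2ccccc2)c1)c1ccc(O[Si](C(C)C)(C(C)C)C(C)C)c(O[Si](C(C)C)(C(C)C)C(C)C)c1 | intermediate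
10 | 2-[3,4-bis(triisopropylsilyloxy)phenyl]-2-[3,4,5-tris(benzyloxy)phenoxy]acetic acid (racemic) | OC(=O)C(Oc1cc(OCc2ccccc2)c(OCc2ccccc2)c(OCc2ccccc2)c1)c1ccc(O[Si](C(C)C)(C(C)C)C(C)C)c(O[Si](C(C)C)(C(C)C)C(C)C)c1 | intermediate
11 | mixed anhydride of 10 with trifluoroacetic acid (racemic) | O=C(OC(=O)C(F)(F)F)C(Oc1cc(OCc2ccccc2)c(OCc2ccccc2)c(OCc2ccccc2)c1)c1ccc(O[Si](C(C)C)(C(C)C)C(C)C)c(O[Si](C(C)C)(C(C)C)C(C)C)c1 | intermediate
12 | 4,5,6-tris(benzyloxy)-2-[3,4-bis(triisopropylsilyloxy)phenyl]benzofuran-3(2H)-one (racemic) | O=C1C(c2ccc(O[Si](C(C)C)(C(C)C)C(C)C)c(O[Si](C(C)C)(C(C)C)C(C)C)c2)Oc2cc(OCc3ccccc3)c(OCc3ccccc3)c(OCc3ccccc3)c12 | intermediate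
13 | 4,5,6-tris(benzyloxy)-3-(tert-butyldimethylsilyloxy)-2-[3,4-bis(triisopropylsilyloxy)phenyl]benzofuran | CC(C)(C)[Si](C)(C)Oc1c(-c2ccc(O[Si](C(C)C)(C(C)C)C(C)C)c(O[Si](C(C)C)(C(C)C)C(C)C)c2)oc2cc(OCc3ccccc3)c(OCc3ccccc3)c(OCc3ccccc3)c12 | intermediate
14 | sodium trichloroacetate | [Na+].[O-]C(=O)C(Cl)(Cl)Cl | starting material
15 | 4,5,6-tris(benzyloxy)-6b-(tert-butyldimethylsilyloxy)-1,1-dichloro-1a-[3,4-bis(triisopropylsilyloxy)phenyl]-1a,6b-dihydro-1H-cyclopropa[b]benzofuran (racemic; ring fusion necessarily cis) | CC(C)(C)[Si](C)(C)OC12c3c(OCc4ccccc4)c(OCc4ccccc4)c(OCc4ccccc4)cc3OC1(c1ccc(O[Si](C(C)C)(C(C)C)C(C)C)c(O[Si](C(C)C)(C(C)C)C(C)C)c1)C2(Cl)Cl | intermediate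
16 | 5,6,7-tris(benzyloxy)-4-(tert-butyldimethylsilyloxy)-3-chloro-2-[3,4-bis(triisopropylsilyloxy)phenyl]chromenylium chloride | CC(C)(C)[Si](C)(C)Oc1c(Cl)c(-c2ccc(O[Si](C(C)C)(C(C)C)C(C)C)c(O[Si](C(C)C)(C(C)C)C(C)C)c2)[o+]c2cc(OCc3ccccc3)c(OCc3ccccc3)c(OCc3ccccc3)c12.[Cl-] | intermediate
17 | 5,6,7-tris(benzyloxy)-3-chloro-2-[3,4-bis(triisopropylsilyloxy)phenyl]-4H-chromen-4-one | O=c1c(Cl)c(-c2ccc(O[Si](C(C)C)(C(C)C)C(C)C)c(O[Si](C(C)C)(C(C)C)C(C)C)c2)oc2cc(OCc3ccccc3)c(OCc3ccccc3)c(OCc3ccccc3)c12 | intermediate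
18 | 5,6,7-trihydroxy-2-[3,4-bis(triisopropylsilyloxy)phenyl]-4H-chromen-4-one | O=c1cc(-c2ccc(O[Si](C(C)C)(C(C)C)C(C)C)c(O[Si](C(C)C)(C(C)C)C(C)C)c2)oc2cc(O)c(O)c(O)c12 | intermediate
19 | 5-hydroxy-4-oxo-2-[3,4-bis(triisopropylsilyloxy)phenyl]-4H-chromene-6,7-diyl bis(hydrogen sulfate) | O=c1cc(-c2ccc(O[Si](C(C)C)(C(C)C)C(C)C)c(O[Si](C(C)C)(C(C)C)C(C)C)c2)oc2cc(OS(=O)(=O)O)c(OS(=O)(=O)O)c(O)c12 | intermediate
20 | 6-hydroxyluteolin 6,7-disulfate (no stereocentre) | O=c1cc(-c2ccc(O)c(O)c2)oc2cc(OS(=O)(=O)O)c(OS(=O)(=O)O)c(O)c12 | target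

Total step count: 12.
Longest linear sequence: 11 steps (4 → 20, steps 2 to 12); the branch from 1 joins at step 5.

Steps most likely to fail

Step 9. The carbene may be consumed by insertion into benzylic C–H bonds or attack on ring A, or the enol ether may lose its silyl group before the carbene arrives. Fallback (known chemistry, a Claisen condensation and cyclodehydration route to the flavone): setting out from 3, ortho C-acetylation (Ac2O, BF3·OEt2, 0 °C → rt) would give 1-[4,5,6-tris(benzyloxy)-2-hydroxyphenyl]ethanone F1. Its dianion (LiN(SiMe3)2, THF, −78 °C → rt) would be condensed with methyl 3,4-bis(triisopropylsilyloxy)benzoate F2 (from methyl 3,4-dihydroxybenzoate, TIPSCl, imidazole, DMF) to give 1-[4,5,6-tris(benzyloxy)-2-hydroxyphenyl]-3-[3,4-bis(triisopropylsilyloxy)phenyl]propane-1,3-dione F3. Cyclodehydration (TsOH cat., toluene, 80 °C) would give 5,6,7-tris(benzyloxy)-2-[3,4-bis(triisopropylsilyloxy)phenyl]-4H-chromen-4-one F4, and hydrogenolysis (H2, Pd/C, EtOAc/MeOH) would return to the route at 18.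

Step 7. The activated α-aryl-α-aryloxy acyl species may ionise with loss of carbon monoxide or form a ketene instead of acylating the ring, and the acid released may strip a protecting group. Fallback (ring closure before ring B is attached): setting out from 3, alkylation with bromoacetic acid (NaH, THF/DMF) would give [3,4,5-tris(benzyloxy)phenoxy]acetic acid F5. Its cyclisation ((CF3CO)2O, CH2Cl2) cannot pass through a stabilised cation and involves no silyl ether, and would give 4,5,6-tris(benzyloxy)benzofuran-3(2H)-one F6. Palladium-catalysed ketone α-arylation (Pd2(dba)3, XPhos, K3PO4, toluene, 80 °C) with 4-bromo-1,2-bis(triisopropylsilyloxy)benzene F7 (from 4-bromocatechol, TIPSCl, imidazole) would return to the route at 12.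

Step 11. The second sulfation next to the first sulfate may stall, or sulfation may spill over to O5, giving ionic mixtures that are hard to separate. Fallback (protected sulfate diesters in place of direct SO3 transfer): setting out from 18, treatment with 2,2,2-trichloroethyl chlorosulfate (Et3N, DMAP, THF, 0 °C → rt) would give the neutral, chromatographable 5-hydroxy-4-oxo-2-[3,4-bis(triisopropylsilyloxy)phenyl]-4H-chromene-6,7-diyl bis(2,2,2-trichloroethyl sulfate) F8. Reductive removal of the trichloroethyl groups (Zn, HCO2NH4, MeOH, rt) would return to the route at 19.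

Further compounds
F1 | step 9 | 1-[4,5,6-tris(benzyloxy)-2-hydroxyphenyl]ethanone | CC(=O)c1c(O)cc(OCc2ccccc2)c(OCc2ccccc2)c1OCc1ccccc1
F2 | step 9 | methyl 3,4-bis(triisopropylsilyloxy)benzoate | COC(=O)c1ccc(O[Si](C(C)C)(C(C)C)C(C)C)c(O[Si](C(C)C)(C(C)C)C(C)C)c1
F3 | step 9 | 1-[4,5,6-tris(benzyloxy)-2-hydroxyphenyl]-3-[3,4-bis(triisopropylsilyloxy)phenyl]propane-1,3-dione | O=C(CC(=O)c1ccc(O[Si](C(C)C)(C(C)C)C(C)C)c(O[Si](C(C)C)(C(C)C)C(C)C)c1)c1c(O)cc(OCc2ccccc2)c(OCc2ccccc2)c1OCc1ccccc1
F4 | step 9 | 5,6,7-tris(benzyloxy)-2-[3,4-bis(triisopropylsilyloxy)phenyl]-4H-chromen-4-one | O=c1cc(-c2ccc(O[Si](C(C)C)(C(C)C)C(C)C)c(O[Si](C(C)C)(C(C)C)C(C)C)c2)oc2cc(OCc3ccccc3)c(OCc3ccccc3)c(OCc3ccccc3)c12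
F5 | step 7 | [3,4,5-tris(benzyloxy)phenoxy]acetic acid | OC(=O)COc1cc(OCc2ccccc2)c(OCc2ccccc2)c(OCc2ccccc2)c1
F6 | step 7 | 4,5,6-tris(benzyloxy)benzofuran-3(2H)-one | O=C1COc2cc(OCc3ccccc3)c(OCc3ccccc3)c(OCc3ccccc3)c12
F7 | step 7 | 4-bromo-1,2-bis(triisopropylsilyloxy)benzene | Brc1ccc(O[Si](C(C)C)(C(C)C)C(C)C)c(O[Si](C(C)C)(C(C)C)C(C)C)c1
F8 | step 11 | 5-hydroxy-4-oxo-2-[3,4-bis(triisopropylsilyloxy)phenyl]-4H-chromene-6,7-diyl bis(2,2,2-trichloroethyl sulfate) | O=c1cc(-c2ccc(O[Si](C(C)C)(C(C)C)C(C)C)c(O[Si](C(C)C)(C(C)C)C(C)C)c2)oc2cc(OS(=O)(=O)OCC(Cl)(Cl)Cl)c(OS(=O)(=O)OCC(Cl)(Cl)Cl)c(O)c12
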